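The route rests on opening the benzo ring (ring B) of the benzofuran at the C7–C7a bond. The key step exploits the way phenol carbon C7 sits next to furan carbon C7a, with H at C6, the arylpropyl chain at C5 and prenyl at C4. This is the array a cyclobutenone delivers when it opens to a dienylketene that closes onto C2 of a 3-furyl group. One thermolysis therefore makes the C7–C7a bond, ring B and the free C7 hydroxyl with all substituents in place. Its precursor is a racemic 4-(3-furyl)-4-prenylcyclobut-2-enone carrying the bis-silylated ring A arylpropyl chain at C3, assembled from a ketene–ethoxyacetylene cycloadduct and an arylpropyllithium.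

Key step: step 11

Remark: benzofuran numbering is O1, C2, C3, C3a, C4–C7, C7a; ring A is the resorcinol ring (chain at C1, oxygens at C2 and C4, 2-methylbut-3-en-2-yl at C5); the target has no stereocentre, so chiral intermediates are racemic; ring A is carried as a mixed bis-silyl ether, TIPS (triisopropylsilyl) on O2 because it must survive the sigmatropic step and sits ortho to the carbanionic chain, TBS (tert-butyldimethylsilyl) on the hindered O4; Ar = 4-[(tert-butyldimethylsilyl)oxy]-5-(2-methylbut-3-en-2-yl)-2-[(triisopropylsilyl)oxy]phenyl.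

Step 1
Reactants: 1 3-furylacetic acid; 2 prenyl bromide (1-bromo-3-methylbut-2-ene)
Product: 4 2-(furan-3-yl)-5-methylhex-4-enoic acid (racemic), via dilithium enediolate 3 (not isolated)
Conditions: LiN(i-Pr)2 (2.2 equiv), THF, −78 to 0 °C; then 2, −78 °C to rt; 1 M HCl work-up
Reagents that add atoms: none
Why: Dianion (enediolate) alkylation of an arylacetic acid, in which the carbon nucleophile displaces the primary allylic bromide by SN2 and the resulting carboxylate resists a second deprotonation, so monoalkylation should dominate; the new stereocentre is racemic and is erased in step 11.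

Step 2
Reactants: 4 2-(furan-3-yl)-5-methylhex-4-enoic acid; 5 ethoxyacetylene
Product: 8 3-ethoxy-4-(furan-3-yl)-4-(3-methylbut-2-en-1-yl)cyclobut-2-en-1-one (racemic), via acid chloride 6 (not isolated), via furyl prenyl ketene 7 (not isolated)
Conditions: 1-chloro-N,N,2-trimethylprop-1-en-1-amine (1.05 equiv), CH2Cl2, 0 °C to rt; then 5 (3 equiv), Et3N (1.5 equiv, slow addition), rt
Reagents that add atoms: none
Why: The α-chloroenamine makes the acid chloride without releasing HCl (safe for furan and prenyl), Et3N dehydrochlorinates it to the aryl alkyl ketene, and the thermal ketene–ynol ether [2+2] cycloaddition is regioselective because the nucleophilic CH terminus of ethoxyacetylene bonds to the ketene carbonyl carbon, which puts OEt at C3 and the furyl/prenyl carbon at C4 as a racemic quaternary centre.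

Step 3
Reactants: 9 2,4-dihydroxybenzaldehyde; 2 prenyl bromide
Product: 10 2-hydroxy-4-[(3-methylbut-2-en-1-yl)oxy]benzaldehyde
Conditions: K2CO3 (1.1 equiv), acetone, reflux
Reagents that add atoms: none
Why: Williamson ether synthesis, selective for O4 because the 2-hydroxyl is locked in a hydrogen bond to the formyl group and is much less nucleophilic, so the mild carbonate base alkylates the 4-phenoxide by SN2 at the primary allylic carbon.

Step 4
Reactants: 10 2-hydroxy-4-[(3-methylbut-2-en-1-yl)oxy]benzaldehyde
Product: 11 4-[(3-methylbut-2-en-1-yl)oxy]-2-[(triisopropylsilyl)oxy]benzaldehyde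
Conditions: TIPSCl (1.3 equiv), imidazole (2.5 equiv), DMF, rt
Reagents that add atoms: chlorotriisopropylsilane, CC(C)[Si](Cl)(C(C)C)C(C)C
Why: Imidazole-assisted phenol silylation, which removes the chelate that would steer the later sigmatropic shift to C3, shields C3 sterically, and installs a silyl group robust to heat, hydride and organolithium reagents.

Step 5
Reactants: 11 4-[(3-methylbut-2-en-1-yl)oxy]-2-[(triisopropylsilyl)oxy]benzaldehyde
Product: 14 4-[(tert-butyldimethylsilyl)oxy]-5-(2-methylbut-3-en-2-yl)-2-[(triisopropylsilyl)oxy]benzaldehyde (ArCHO), via ortho dienone 12 (not isolated), via hindered phenol 13 (not isolated)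
Conditions: PhNEt2, 190 °C, Ar; cool to rt; then TBSCl (1.5 equiv), imidazole (3 equiv), DMAP (cat.), DMF, 40 °C
Reagents that add atoms: tert-butylchlorodimethylsilane, CC(C)(C)[Si](C)(C)Cl
Why: Aromatic Claisen rearrangement, in which the [3,3] shift should deliver the allyl unit with inversion (as the 1,1-dimethylallyl group) to the open, unshielded C5 rather than to C3 between the two oxygens, the dienone enolizes in the basic amine, and silylation in the same flask caps the acid-sensitive ortho-(1,1-dimethylallyl)phenol before isolation.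

Step 6
Reactants: 14 ArCHO; 15 ethyl (triphenylphosphoranylidene)acetate
Product: 16 ethyl (E)-3-Ar-prop-2-enoate
Conditions: 15 (1.3 equiv), toluene, 80 °C
Reagents that add atoms: none
Why: Wittig olefination with a stabilized ylide under neutral conditions that leave both aryl silyl ethers intact and should give mainly the E-enoate, whose geometry does not matter because the double bond is reduced in step 7.

Step 7
Reactants: 16 ethyl (E)-3-Ar-prop-2-enoate
Product: 17 ethyl 3-Ar-propanoate
Conditions: Cu(OAc)2·H2O (3 mol %), 1,2-bis(diphenylphosphino)benzene (3 mol %), (EtO)2MeSiH (2 equiv), t-BuOH (2 equiv), toluene, rt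
Reagents that add atoms: none
Why: CuH-catalysed conjugate reduction, in which the phosphine-ligated copper hydride adds hydride to the β-carbon of the enoate and t-BuOH protonates the copper enolate, while the unactivated vinyl group and the silyl ethers are not touched under these mild conditions.

Step 8
Reactants: 17 ethyl 3-Ar-propanoate
Product: 18 3-Ar-propan-1-ol
Conditions: i-Bu2AlH (2.5 equiv), CH2Cl2, −78 to 0 °C; aq. potassium sodium tartrate work-up
Reagents that add atoms: none
Why: Ester reduction by an aluminium hydride, with two hydride transfers at low temperature giving the primary alcohol while aryl silyl ethers and the isolated alkene survive because hydroalumination needs heat.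

Step 9
Reactants: 18 3-Ar-propan-1-ol
Product: 19 1-Ar-3-iodopropane
Conditions: I2 (1.3 equiv), PPh3 (1.3 equiv), imidazole (2 equiv), CH2Cl2, 0 °C to rt
Reagents that add atoms: iodine, [I][I]
Why: Appel-type iodination, in which the alcohol is activated as an alkoxyphosphonium ion and displaced by iodide in an SN2 step under buffered, non-acidic conditions compatible with silyl ethers and the vinyl group.

Step 10
Reactants: 19 1-Ar-3-iodopropane; 8 3-ethoxy-4-(furan-3-yl)-4-(3-methylbut-2-en-1-yl)cyclobut-2-en-1-one
Product: 22 3-(3-Ar-propyl)-4-(furan-3-yl)-4-(3-methylbut-2-en-1-yl)cyclobut-2-en-1-one (racemic), via arylpropyllithium 20 (not isolated), via lithium cyclobutenolate 21 (not isolated)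
Conditions: 19 (1.2 equiv), t-BuLi (2.1 equiv per 19), Et2O–pentane, −78 °C; then 8 (1.0 equiv), Et2O, −78 °C; then 1 M HCl, THF, 0 °C to rt
Reagents that add atoms: water, O
Why: Iodine–lithium exchange gives the primary alkyllithium, which adds 1,2 to the strained carbonyl of the vinylogous ester (no enolizable proton at the quaternary C4), and acid hydrolysis of the 3-ethoxycyclobutenol ionizes the tertiary allylic alcohol and turns the enol ether carbon into the new carbonyl, a vinylogous ester carbonyl transposition that places the chain at C3 while the quaternary centre stays racemic.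

Step 11
Reactants: 22 3-(3-Ar-propyl)-4-(furan-3-yl)-4-(3-methylbut-2-en-1-yl)cyclobut-2-en-1-one
Product: 25 5-(3-Ar-propyl)-4-(3-methylbut-2-en-1-yl)-1-benzofuran-7-ol, via dienylketene 23 (not isolated), via cyclohexadienone 24 (not isolated)
Conditions: toluene (degassed, 0.01 M), 110 °C, Ar
Reagents that add atoms: none
Why: Heating should open the C1–C4 bond of 22 by conrotatory 4π electrocyclic ring opening to dienylketene 23, whose ketene carbon (future C7) bonds to furan C2 (future C7a) in a thermally allowed disrotatory 6π-electrocyclization across the furan C2–C3 bond, and cyclohexadienone 24 then enolizes to the phenol. The closest known reaction type is the thermal ring expansion of 4-aryl- and 4-heteroarylcyclobutenones to naphthols and fused heteroaromatic phenols. Ring B is closed by this 6π-electrocyclization, which forms C7–C7a. No stereocentre is created: the quaternary carbon of 22 becomes aromatic C4 and the transient C7a–H centre of 24 is lost on enolization. The step needs the furyl group rather than the prenyl group to turn toward the ketene, which the substrate secures because ring opening is reversible while closure onto furan followed by aromatization is not, so the unproductive rotamer re-closes and drains through the productive one, helped by the trisubstituted prenyl alkene being a mismatched partner for intramolecular ketene cycloaddition. It also needs closure at furan C2 and not C4, which is secured because only C2 closure gives an aromatic benzofuran whereas C4 closure would give an o-quinoid isobenzofuran; high dilution protects the new phenol from acylation by ketene.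

Step 12
Reactants: 25 5-(3-Ar-propyl)-4-(3-methylbut-2-en-1-yl)-1-benzofuran-7-ol
Product: 26 4-{3-[7-hydroxy-4-(3-methylbut-2-en-1-yl)-1-benzofuran-5-yl]propyl}-6-(2-methylbut-3-en-2-yl)benzene-1,3-diol (CNP0288359.0)
Conditions: Bu4NF (2.5 equiv), AcOH (2.5 equiv), THF, 0 °C to rt
Reagents that add atoms: none
Why: Fluoride-mediated desilylation, driven by Si–F bond formation, should release both ring A phenols under acetic acid buffering, with furan, prenyl and 1,1-dimethylallyl groups inert to fluoride and no strong acid present that could cyclize the ortho-(1,1-dimethylallyl)phenol.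

Compound list
1 | 3-furylacetic acid | OC(=O)Cc1ccoc1 | starting material
2 | prenyl bromide (1-bromo-3-methylbut-2-ene) | CC(C)=CCBr | starting material
3 | dilithium enediolate of 3-furylacetic acid (formed in situ) | [Li+].[Li+].[O-]C([O-])=Cc1ccoc1 | intermediate
4 | 2-(furan-3-yl)-5-methylhex-4-enoic acid (racemic) | OC(=O)C(CC=C(C)C)c1ccoc1 | intermediate
5 | ethoxyacetylene | CCOC#C | starting material
6 | 2-(furan-3-yl)-5-methylhex-4-enoyl chloride (racemic, formed in situ) | ClC(=O)C(CC=C(C)C)c1ccoc1 | intermediate
7 | 2-(furan-3-yl)-5-methylhexa-1,4-dien-1-one (ketene, formed in situ) | O=C=C(CC=C(C)C)c1ccoc1 | intermediate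
8 | 3-ethoxy-4-(furan-3-yl)-4-(3-methylbut-2-en-1-yl)cyclobut-2-en-1-one (racemic) | O=C1C=C(OCC)C1(CC=C(C)C)c1ccoc1 | intermediate
9 | 2,4-dihydroxybenzaldehyde | O=Cc1ccc(O)cc1O | starting material
10 | 2-hydroxy-4-[(3-methylbut-2-en-1-yl)oxy]benzaldehyde | O=Cc1ccc(OCC=C(C)C)cc1O | intermediate
11 | 4-[(3-methylbut-2-en-1-yl)oxy]-2-[(triisopropylsilyl)oxy]benzaldehyde | O=Cc1ccc(OCC=C(C)C)cc1O[Si](C(C)C)(C(C)C)C(C)C | intermediate
12 | 3-(2-methylbut-3-en-2-yl)-4-oxo-6-[(triisopropylsilyl)oxy]cyclohexa-1,5-diene-1-carbaldehyde (racemic, formed in situ) | O=C1C=C(O[Si](C(C)C)(C(C)C)C(C)C)C(C=O)=CC1C(C)(C)C=C | intermediate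
13 | 4-hydroxy-5-(2-methylbut-3-en-2-yl)-2-[(triisopropylsilyl)oxy]benzaldehyde (formed in situ) | O=Cc1cc(C(C)(C)C=C)c(O)cc1O[Si](C(C)C)(C(C)C)C(C)C | intermediate
14 | 4-[(tert-butyldimethylsilyl)oxy]-5-(2-methylbut-3-en-2-yl)-2-[(triisopropylsilyl)oxy]benzaldehyde (ArCHO) | O=Cc1cc(C(C)(C)C=C)c(O[Si](C)(C)C(C)(C)C)cc1O[Si](C(C)C)(C(C)C)C(C)C | intermediate
15 | ethyl (triphenylphosphoranylidene)acetate | CCOC(=O)C=P(c1ccccc1)(c1ccccc1)c1ccccc1 | starting material
16 | ethyl (E)-3-Ar-prop-2-enoate | CCOC(=O)/C=C/c1cc(C(C)(C)C=C)c(O[Si](C)(C)C(C)(C)C)cc1O[Si](C(C)C)(C(C)C)C(C)C | intermediate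
17 | ethyl 3-Ar-propanoate | CCOC(=O)CCc1cc(C(C)(C)C=C)c(O[Si](C)(C)C(C)(C)C)cc1O[Si](C(C)C)(C(C)C)C(C)C | intermediate
18 | 3-Ar-propan-1-ol | OCCCc1cc(C(C)(C)C=C)c(O[Si](C)(C)C(C)(C)C)cc1O[Si](C(C)C)(C(C)C)C(C)C | intermediate
19 | 1-Ar-3-iodopropane | ICCCc1cc(C(C)(C)C=C)c(O[Si](C)(C)C(C)(C)C)cc1O[Si](C(C)C)(C(C)C)C(C)C | intermediate
20 | (3-Ar-propyl)lithium (formed in situ) | [Li]CCCc1cc(C(C)(C)C=C)c(O[Si](C)(C)C(C)(C)C)cc1O[Si](C(C)C)(C(C)C)C(C)C | intermediate
21 | lithium 1-(3-Ar-propyl)-3-ethoxy-4-(furan-3-yl)-4-(3-methylbut-2-en-1-yl)cyclobut-2-en-1-olate (racemic diastereomers, formed in situ) | [Li+].[O-]C1(CCCc2cc(C(C)(C)C=C)c(O[Si](C)(C)C(C)(C)C)cc2O[Si](C(C)C)(C(C)C)C(C)C)C=C(OCC)C1(CC=C(C)C)c1ccoc1 | intermediate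
22 | 3-(3-Ar-propyl)-4-(furan-3-yl)-4-(3-methylbut-2-en-1-yl)cyclobut-2-en-1-one (racemic) | O=C1C=C(CCCc2cc(C(C)(C)C=C)c(O[Si](C)(C)C(C)(C)C)cc2O[Si](C(C)C)(C(C)C)C(C)C)C1(CC=C(C)C)c1ccoc1 | intermediate
23 | (3Z)-3-(3-Ar-propyl)-4-(furan-3-yl)-7-methylocta-1,3,6-trien-1-one (dienylketene, formed in situ) | O=C=C/C(CCCc1cc(C(C)(C)C=C)c(O[Si](C)(C)C(C)(C)C)cc1O[Si](C(C)C)(C(C)C)C(C)C)=C(/CC=C(C)C)c1ccoc1 | intermediate
24 | 5-(3-Ar-propyl)-4-(3-methylbut-2-en-1-yl)-1-benzofuran-7(7aH)-one (racemic, formed in situ) | O=C1C=C(CCCc2cc(C(C)(C)C=C)c(O[Si](C)(C)C(C)(C)C)cc2O[Si](C(C)C)(C(C)C)C(C)C)C(CC=C(C)C)=C2C=COC12 | intermediate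
25 | 5-(3-Ar-propyl)-4-(3-methylbut-2-en-1-yl)-1-benzofuran-7-ol | C=CC(C)(C)c1cc(CCCc2cc(O)c3occc3c2CC=C(C)C)c(O[Si](C(C)C)(C(C)C)C(C)C)cc1O[Si](C)(C)C(C)(C)C | intermediate
26 | 4-{3-[7-hydroxy-4-(3-methylbut-2-en-1-yl)-1-benzofuran-5-yl]propyl}-6-(2-methylbut-3-en-2-yl)benzene-1,3-diol (CNP0288359.0) | C=CC(C)(C)c1cc(CCCc2cc(O)c3occc3c2CC=C(C)C)c(O)cc1O | target

Total step count: 12. Longest linear sequence: 10 steps (steps 3 to 12, from 2,4-dihydroxybenzaldehyde); the cyclobutenone branch (steps 1 and 2) joins at step 10.

Steps most likely to fail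

Step 11. The dienylketene may be consumed by intramolecular cycloaddition with the prenyl double bond whenever the prenyl group, not the furyl group, has turned toward the ketene. The new phenol may also be acylated by ketene still present. Both are favoured by the temperature that thermal ring opening needs. The fallback sets out from 22 and comes back at 25: the ketene is generated by photochemical electrocyclic ring opening (350 nm, degassed THF, 20 °C, 0.005 M, flow reactor of fluoropolymer tubing) instead of thermolysis. At ambient temperature closure onto the furan should still proceed, whereas cycloaddition with the trisubstituted alkene and bimolecular esterification are slow, and an unproductive ketene rotamer re-closes to 22 and is excited again. This fallback makes no new compound (F0).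

Step 5. The allyl unit may migrate to C3 instead of C5. The 1,1-dimethylallyl group may isomerize by the abnormal Claisen pathway (phenol-to-alkene hydrogen shift), the phenol may add to its own vinyl group, or the prenyl group may be lost at 190 °C. The fallback sets out from 9 and comes back at 17, installing the tertiary allyl group by cross-coupling instead of a sigmatropic shift. Bromination of 9 (Br2, AcOH, rt) should give 5-bromo-2,4-dihydroxybenzaldehyde F1. Selective silylation of the non-chelated 4-hydroxyl (TBSCl, imidazole, CH2Cl2, 0 °C) gives 5-bromo-4-[(tert-butyldimethylsilyl)oxy]-2-hydroxybenzaldehyde F2. TIPSCl, imidazole, DMF then gives 5-bromo-4-[(tert-butyldimethylsilyl)oxy]-2-[(triisopropylsilyl)oxy]benzaldehyde F3. Wittig reaction with 15 as in step 6 gives ethyl (E)-3-{5-bromo-4-[(tert-butyldimethylsilyl)oxy]-2-[(triisopropylsilyl)oxy]phenyl}prop-2-enoate F4. Conjugate reduction as in step 7 gives ethyl 3-{5-bromo-4-[(tert-butyldimethylsilyl)oxy]-2-[(triisopropylsilyl)oxy]phenyl}propanoate F5. A γ-selective Suzuki–Miyaura coupling of F5 with prenylboronic acid pinacol ester (Pd(OAc)2, bulky dialkylbiarylphosphine ligand, K3PO4, THF–H2O, 40 °C) transfers the allyl group with allylic transposition and gives 17. The coupling is placed at the ester stage so that no aldehyde is present to be allylborated.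

Step 10. The iodine–lithium exchange may be incomplete or give Wurtz-type coupling, the alkyllithium may attack silicon, it may add in a conjugate sense or cleave the strained vinylogous ester, or the cyclobutenol may ring-open during the acid treatment. The fallback sets out from 8 and 19 and comes back at 22, forming the C3–chain bond by cross-coupling instead of carbonyl addition and transposition. Hydrolysis of 8 (1 M HCl, THF, rt) gives 4-(furan-3-yl)-3-hydroxy-4-(3-methylbut-2-en-1-yl)cyclobut-2-en-1-one F6, the enol of a symmetrical 2,2-disubstituted cyclobutane-1,3-dione, so only one enol triflate can form. Tf2O, 2,6-lutidine, CH2Cl2, −78 °C gives 4-(furan-3-yl)-4-(3-methylbut-2-en-1-yl)-3-oxocyclobut-1-en-1-yl trifluoromethanesulfonate F7. Zinc insertion into 19 (Zn dust, LiCl, THF, 40 °C) gives (3-Ar-propyl)zinc iodide F8. Negishi coupling of F7 with F8 (PdCl2(dppf), THF, rt) gives 22 without any organolithium.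

Further compounds
F0 | step 11 | none | none
F1 | step 5 | 5-bromo-2,4-dihydroxybenzaldehyde | O=Cc1cc(Br)c(O)cc1O
F2 | step 5 | 5-bromo-4-[(tert-butyldimethylsilyl)oxy]-2-hydroxybenzaldehyde | O=Cc1cc(Br)c(O[Si](C)(C)C(C)(C)C)cc1O
F3 | step 5 | 5-bromo-4-[(tert-butyldimethylsilyl)oxy]-2-[(triisopropylsilyl)oxy]benzaldehyde | O=Cc1cc(Br)c(O[Si](C)(C)C(C)(C)C)cc1O[Si](C(C)C)(C(C)C)C(C)C
F4 | step 5 | ethyl (E)-3-{5-bromo-4-[(tert-butyldimethylsilyl)oxy]-2-[(triisopropylsilyl)oxy]phenyl}prop-2-enoate | CCOC(=O)/C=C/c1cc(Br)c(O[Si](C)(C)C(C)(C)C)cc1O[Si](C(C)C)(C(C)C)C(C)C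
F5 | step 5 | ethyl 3-{5-bromo-4-[(tert-butyldimethylsilyl)oxy]-2-[(triisopropylsilyl)oxy]phenyl}propanoate | CCOC(=O)CCc1cc(Br)c(O[Si](C)(C)C(C)(C)C)cc1O[Si](C(C)C)(C(C)C)C(C)C
F6 | step 10 | 4-(furan-3-yl)-3-hydroxy-4-(3-methylbut-2-en-1-yl)cyclobut-2-en-1-one (racemic) | O=C1C=C(O)C1(CC=C(C)C)c1ccoc1
F7 | step 10 | 4-(furan-3-yl)-4-(3-methylbut-2-en-1-yl)-3-oxocyclobut-1-en-1-yl trifluoromethanesulfonate (racemic) | O=C1C=C(OS(=O)(=O)C(F)(F)F)C1(CC=C(C)C)c1ccoc1
F8 | step 10 | (3-Ar-propyl)zinc iodide | I[Zn]CCCc1cc(C(C)(C)C=C)c(O[Si](C)(C)C(C)(C)C)cc1O[Si](C(C)C)(C(C)C)C(C)C
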